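## Retrosynthetic overview

1. The target is 1-(3,4-dihydroxyphenyl)icosan-5-one. Its only ring, the catechol benzene ring, is bought and carried through, so no ring is formed in the route.
2. The free catechol and the saturated C3–C4 link come from one global hydrogenation of an O,O'-dibenzyl (E)-3-en-5-one.
3. The enone comes from a β-hydroxy ketone by dehydration. The key C3–C4 bond is made by crossed aldol addition of the kinetic lithium enolate of heptadecan-2-one to 3-[3,4-bis(benzyloxy)phenyl]propanal.
4. The aldehyde comes from dihydrocaffeic acid by esterification, O-benzylation, reduction and oxidation.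

Assumption: the target SMILES contains no stereocentre and no stereogenic double bond, so "single enantiomer" is taken to mean the achiral compound itself and no enantiocontrol is needed.

## Route

Step 1
Reactants: 1 3-(3,4-dihydroxyphenyl)propanoic acid (dihydrocaffeic acid)
Product: 2 methyl 3-(3,4-dihydroxyphenyl)propanoate
Conditions: MeOH, cat. H2SO4, reflux, N2
Reagents that add atoms: methanol, CO
Why: Fischer esterification in a large excess of methanol drives the equilibrium to the methyl ester and leaves the catechol untouched.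

Step 2
Reactants: 2 methyl 3-(3,4-dihydroxyphenyl)propanoate
Product: 3 methyl 3-[3,4-bis(benzyloxy)phenyl]propanoate
Conditions: BnBr (2.4 equiv), K2CO3 (3 equiv), DMF, 60 °C, N2
Reagents that add atoms: benzyl bromide, BrCc1ccccc1
Why: Williamson ether synthesis; the two phenoxides are alkylated by the benzylic bromide (SN2) while the methyl ester is inert to K2CO3 in DMF.

Step 3
Reactants: 3 methyl 3-[3,4-bis(benzyloxy)phenyl]propanoate
Product: 4 3-[3,4-bis(benzyloxy)phenyl]propan-1-ol
Conditions: LiAlH4 (1.0 equiv), THF, 0 °C to rt; H2O/NaOH work-up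
Reagents that add atoms: none
Why: Hydride reduction of an ester to the primary alcohol by LiAlH4; aryl benzyl ethers are stable to hydride.

Step 4
Reactants: 4 3-[3,4-bis(benzyloxy)phenyl]propan-1-ol
Product: 5 3-[3,4-bis(benzyloxy)phenyl]propanal
Conditions: Dess–Martin periodinane (1.2 equiv), CH2Cl2, 0 °C to rt; used at once in step 5
Reagents that add atoms: none
Why: Dess–Martin oxidation stops cleanly at the aldehyde under near-neutral, non-aqueous conditions, so no over-oxidation or aldol self-condensation occurs.

Step 5
Reactants: 5 3-[3,4-bis(benzyloxy)phenyl]propanal; 6 heptadecan-2-one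
Product: 8 (±)-1-[3,4-bis(benzyloxy)phenyl]-3-hydroxyicosan-5-one, via lithium heptadec-1-en-2-olate 7 (not isolated)
Conditions: LiN(iPr)2 (LDA, 1.3 equiv), THF, −78 °C, add 6 (1.25 equiv) slowly, 45 min; then 5 (1.0 equiv), −78 °C, 30 min; AcOH quench at −78 °C
Reagents that add atoms: none
Why: Directed crossed aldol addition: kinetic deprotonation by LDA at −78 °C takes place at the less hindered CH3 side, and the lithium enolate adds to the aldehyde faster than it transfers a proton; the new C3 carbinol centre forms as a racemate, which is harmless because it is removed in step 6.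

Step 6
Reactants: 8 (±)-1-[3,4-bis(benzyloxy)phenyl]-3-hydroxyicosan-5-one
Product: 10 (E)-1-[3,4-bis(benzyloxy)phenyl]icos-3-en-5-one, via β-mesyloxy ketone 9 (not isolated)
Conditions: MsCl (1.5 equiv), Et3N (4 equiv), CH2Cl2, 0 °C to rt
Reagents that add atoms: none
Why: Mesylation followed by base-mediated E1cB elimination of the β-mesyloxy ketone gives the conjugated, thermodynamically favoured E-enone; the alkene geometry is not carried into the target.

Step 7
Reactants: 10 (E)-1-[3,4-bis(benzyloxy)phenyl]icos-3-en-5-one
Product: 12 1-(3,4-dihydroxyphenyl)icosan-5-one, via 1-[3,4-bis(benzyloxy)phenyl]icosan-5-one 11 (not isolated)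
Conditions: H2 (1 atm), 10% Pd/C, EtOAc/EtOH 1:1, rt; filter and concentrate under N2
Reagents that add atoms: none
Why: Catalytic hydrogenation saturates the enone C=C first, then hydrogenolysis cleaves both aryl benzyl ethers, while the isolated aliphatic ketone is not reduced over Pd/C at 1 atm.

## Compound list

1 | 3-(3,4-dihydroxyphenyl)propanoic acid | OC(=O)CCc1ccc(O)c(O)c1 | starting material
2 | methyl 3-(3,4-dihydroxyphenyl)propanoate | COC(=O)CCc1ccc(O)c(O)c1 | intermediate
3 | methyl 3-[3,4-bis(benzyloxy)phenyl]propanoate | COC(=O)CCc1ccc(OCc2ccccc2)c(OCc2ccccc2)c1 | intermediate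
4 | 3-[3,4-bis(benzyloxy)phenyl]propan-1-ol | OCCCc1ccc(OCc2ccccc2)c(OCc2ccccc2)c1 | intermediate
5 | 3-[3,4-bis(benzyloxy)phenyl]propanal | O=CCCc1ccc(OCc2ccccc2)c(OCc2ccccc2)c1 | intermediate
6 | heptadecan-2-one | CCCCCCCCCCCCCCCC(C)=O | starting material
7 | lithium heptadec-1-en-2-olate (kinetic enolate, not isolated) | [Li+].[O-]C(=C)CCCCCCCCCCCCCCC | intermediate
8 | (±)-1-[3,4-bis(benzyloxy)phenyl]-3-hydroxyicosan-5-one (racemic) | CCCCCCCCCCCCCCCC(=O)CC(O)CCc1ccc(OCc2ccccc2)c(OCc2ccccc2)c1 | intermediate
9 | (±)-1-[3,4-bis(benzyloxy)phenyl]-5-oxoicosan-3-yl methanesulfonate (not isolated) | CCCCCCCCCCCCCCCC(=O)CC(OS(C)(=O)=O)CCc1ccc(OCc2ccccc2)c(OCc2ccccc2)c1 | intermediate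
10 | (E)-1-[3,4-bis(benzyloxy)phenyl]icos-3-en-5-one | CCCCCCCCCCCCCCCC(=O)/C=C/CCc1ccc(OCc2ccccc2)c(OCc2ccccc2)c1 | intermediate
11 | 1-[3,4-bis(benzyloxy)phenyl]icosan-5-one (not isolated) | CCCCCCCCCCCCCCCC(=O)CCCCc1ccc(OCc2ccccc2)c(OCc2ccccc2)c1 | intermediate
12 | 1-(3,4-dihydroxyphenyl)icosan-5-one | CCCCCCCCCCCCCCCC(=O)CCCCc1ccc(O)c(O)c1 | target

## Totals and risks

Total step count: 7. Longest linear sequence: 7 steps (1 to 12); ketone 6 is bought and enters at step 5.

The three steps most likely to fail, most likely first:

**Step 5 (aldol addition).** The risks are partial enolisation at the internal CH2 of 6 (typically about 10–15 % of the regioisomeric enolate), poor solubility of the long-chain ketone at −78 °C, and self-condensation of 5. The fallback sets out from 5 and comes back to the route at 12, with the regiochemistry fixed by a doubly activated methylene. Palmitoyl chloride and Meldrum's acid (pyridine, CH2Cl2, 0 °C) give 5-(1-hydroxyhexadecylidene)-2,2-dimethyl-1,3-dioxane-4,6-dione F1. Heating with benzyl alcohol in toluene gives benzyl 3-oxooctadecanoate F2. Knoevenagel condensation of F2 with 5 (cat. piperidine/AcOH, CH2Cl2, 0 °C, or TiCl4/pyridine) gives benzyl 2-{3-[3,4-bis(benzyloxy)phenyl]propylidene}-3-oxooctadecanoate F3 as an E/Z mixture, which does not matter. H2 over Pd/C in EtOAc saturates the alkene and removes all three benzyl groups to give 2-[3-(3,4-dihydroxyphenyl)propyl]-3-oxooctadecanoic acid F4. This β-keto acid loses CO2 on warming to about 60 °C and gives 12.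

**Step 7 (global hydrogenation).** The risks are stalling at a mono-benzyl ether, ketal formation in the alcohol co-solvent, and air oxidation of the catechol on the catalyst. The fallback sets out from 10 and comes back at 12, separating the two events and removing the benzyl groups without hydrogen. Conjugate reduction of 10 with [(Ph3P)CuH]6 (Stryker's reagent) in wet toluene gives 11, this time isolated. BCl3 with pentamethylbenzene as cation scavenger in CH2Cl2 at −78 °C then cleaves both benzyl ethers to give 12. This detour makes no compound outside the compound list (F0).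

**Step 4 (oxidation to aldehyde 5).** The 3-arylpropanal is enolisable and air-sensitive and can self-condense or oxidise on storage or chromatography. The fallback sets out from 3 and comes back at 5, releasing the aldehyde only on cold work-up. Ester 3 with MeNH(OMe)·HCl and iPrMgCl in THF at −20 °C gives 3-[3,4-bis(benzyloxy)phenyl]-N-methoxy-N-methylpropanamide F5, a stable, storable compound. Reduction with iBu2AlH in THF at −78 °C stops at the chelated hemiaminal, and cold aqueous work-up gives 5, which is taken straight into step 5.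

## Further compounds

F1 | step 5 | 5-(1-hydroxyhexadecylidene)-2,2-dimethyl-1,3-dioxane-4,6-dione | CCCCCCCCCCCCCCCC(O)=C1C(=O)OC(C)(C)OC1=O
F2 | step 5 | benzyl 3-oxooctadecanoate | CCCCCCCCCCCCCCCC(=O)CC(=O)OCc1ccccc1
F3 | step 5 | benzyl 2-{3-[3,4-bis(benzyloxy)phenyl]propylidene}-3-oxooctadecanoate (E/Z mixture) | CCCCCCCCCCCCCCCC(=O)C(=CCCc1ccc(OCc2ccccc2)c(OCc2ccccc2)c1)C(=O)OCc1ccccc1
F4 | step 5 | 2-[3-(3,4-dihydroxyphenyl)propyl]-3-oxooctadecanoic acid (racemic) | CCCCCCCCCCCCCCCC(=O)C(CCCc1ccc(O)c(O)c1)C(O)=O
F0 | step 7 | none | none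
F5 | step 4 | 3-[3,4-bis(benzyloxy)phenyl]-N-methoxy-N-methylpropanamide | CON(C)C(=O)CCc1ccc(OCc2ccccc2)c(OCc2ccccc2)c1
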